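The route rests on cutting two neighbouring positions of ring A (the trihydroxyphenyl ring) at once. One cut is the bond from ring carbon C1′ to the ketone carbon C1. The other is the bond from C2′ to its phenolic oxygen. These two substituents are vicinal and the remaining oxygens sit at C4′ and C6′, so ring A maps onto 3,5-dimethoxybenzyne. In one operation 11-(2-methoxyphenyl)undecanoic acid adds across this aryne, oxygen first and acyl second, which forges the aryl C–O and aryl C–C1 bonds. The aryne precursor is 3,5-dimethoxy-2-(trimethylsilyl)phenyl triflate. The acid, which carries ring B, comes from a B-alkyl Suzuki coupling. Cleavage of three methyl ethers ends the route.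

Key step: step 6

Remark: the target is achiral (no stereocentre, no stereogenic double bond), so the SMILES carry no stereodescriptors. Primed numbers denote ring A (C1′ bears the acyl group). Unprimed numbers denote the chain (C1 = ketone carbon, C11 = benzylic carbon on ring B).

Step 1
Reactants: 1 3,5-dimethoxyphenol
Product: 2 3,5-dimethoxyphenyl N-isopropylcarbamate
Conditions: i-PrNCO (1.5 equiv), Et3N (0.2 equiv), CH2Cl2, rt
Reagents that add atoms: isopropyl isocyanate, CC(C)N=C=O
Why: Amine-catalysed addition of the phenol O–H across the isocyanate (carbamoylation) should cleanly install a strong ortho-directing group that can later be removed under mild basic conditions.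

Step 2
Reactants: 2 3,5-dimethoxyphenyl N-isopropylcarbamate
Product: 6 3,5-dimethoxy-2-(trimethylsilyl)phenyl N-isopropylcarbamate, via N-TBS carbamate 3 (not isolated), via C2 aryllithium 4 (not isolated), via N-TBS C2-TMS carbamate 5 (not isolated)
Conditions: TBSOTf (1.1 equiv), TMEDA (1.1 equiv), Et2O, 0 °C to rt; n-BuLi (2 equiv), TMEDA (2 equiv), −78 °C; TMSCl (3 equiv), −78 °C to rt; cold aq NaHSO4, brief
Reagents that add atoms: chlorotrimethylsilane, C[Si](C)(C)Cl
Why: In this directed ortho-metalation the in situ N-silylation masks the N–H, the carbamate carbonyl steers n-BuLi/TMEDA to the C–H between carbamate and methoxy (two such sites, equivalent by symmetry, both more activated than the site between the two weaker methoxy directors), the aryllithium resists anionic Fries migration at −78 °C until TMSCl captures it, and the labile N–Si bond is hydrolysed on work-up.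

Step 3
Reactants: 6 3,5-dimethoxy-2-(trimethylsilyl)phenyl N-isopropylcarbamate
Product: 8 3,5-dimethoxy-2-(trimethylsilyl)phenyl trifluoromethanesulfonate, via 3,5-dimethoxy-2-(trimethylsilyl)phenol 7 (not isolated)
Conditions: DBU (1.5 equiv), Et2NH (1.2 equiv), MeCN, 40 °C; then PhNTf2 (1.5 equiv), rt
Reagents that add atoms: N-phenylbis(trifluoromethanesulfonimide), O=S(=O)(N(c1ccccc1)S(=O)(=O)C(F)(F)F)C(F)(F)F
Why: DBU removes the carbamate N–H and triggers E1cB expulsion of the phenoxide, Et2NH binds the isocyanate fragment as a urea, and O-triflation with PhNTf2 follows in the same flask, so the protodesilylation-prone ortho-silylphenol is never handled.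

Step 4
Reactants: 9 methyl undec-10-enoate; 10 2-bromoanisole
Product: 12 methyl 11-(2-methoxyphenyl)undecanoate, via B-alkyl-9-BBN adduct 11 (not isolated)
Conditions: 9-BBN (1.1 equiv), THF, 0 °C to rt; then 10 (0.95 equiv), PdCl2(dppf) (3 mol %), K2CO3 (3 equiv), THF/DMF/H2O, 50–60 °C
Reagents that add atoms: none
Why: 9-BBN hydroborates the terminal alkene anti-Markovnikov without touching the ester, and the primary borane then undergoes B-alkyl Suzuki–Miyaura coupling with the aryl bromide, where the wide-bite dppf ligand favours reductive elimination over beta-hydride loss and the carbonate base spares the ester.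

Step 5
Reactants: 12 methyl 11-(2-methoxyphenyl)undecanoate
Product: 13 11-(2-methoxyphenyl)undecanoic acid
Conditions: LiOH (3 equiv), THF/MeOH/H2O, rt; then 1 M HCl
Reagents that add atoms: lithium hydroxide, [Li+].[OH-]
Why: This is a plain saponification (acyl substitution by hydroxide) of an unhindered methyl ester in a molecule with no other base-sensitive group.

Step 6
Reactants: 8 3,5-dimethoxy-2-(trimethylsilyl)phenyl trifluoromethanesulfonate; 13 11-(2-methoxyphenyl)undecanoic acid
Product: 15 1-(2-hydroxy-4,6-dimethoxyphenyl)-11-(2-methoxyphenyl)undecan-1-one, via 3,5-dimethoxybenzyne 14 (not isolated)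
Conditions: 13 (1.0 equiv), 8 (1.5 equiv), dried CsF (4 equiv), THF (0.02 M), sealed pressure tube, 125 °C, 24 h; aq NH4Cl
Reagents that add atoms: none
Why: Fluoride attacks silicon in 8 and triflate departs, which releases aryne 14 with its triple bond between the future C1′ and C2′ of ring A and a methoxy group on C6′ next to C1′. That methoxy group withdraws electron density through the sigma frame and bends the aryne, so the carboxylate oxygen of 13 bonds to C2′, the distal and more electrophilic end, and the negative charge arises on C1′ beside the methoxy group. The aryl anion then adds to the adjacent ester carbonyl (4-exo-trig) and the strained four-membered alkoxide opens at once by C–O scission to the ketone and the phenoxide, so no ring persists and no stereocentre is formed. The closest known reaction type is the formal insertion of arynes generated from ortho-silylaryl triflates into the C–O bond of carboxylic acids, which delivers ortho-hydroxyaryl ketones and is mechanistically akin to an anionic ortho-Fries shift. Two selectivities are needed: regioselectivity, which the C6′ methoxy group secures and which puts C1 between OH and OMe and para to the second OMe, and acyl transfer in preference to protonation of the aryl anion, which dry CsF, high dilution in aprotic THF and 125 °C should favour. The anisole of ring B and the saturated C2–C11 chain offer nothing that reacts with fluoride or competes with the carboxylate for the aryne.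

Step 7
Reactants: 15 1-(2-hydroxy-4,6-dimethoxyphenyl)-11-(2-methoxyphenyl)undecan-1-one
Product: 16 11-(2-hydroxyphenyl)-1-(2,4,6-trihydroxyphenyl)undecan-1-one
Conditions: BBr3 (8 equiv), CH2Cl2, −78 °C to rt, 24 h; then ice-water
Reagents that add atoms: none
Why: In this Lewis-acid aryl methyl ether cleavage BBr3 binds each ether oxygen and bromide removes the methyl group by SN2, chelation helps the ether ortho to the ketone, excess reagent and long contact at rt are planned for the deactivated para ether, and the ketone, chain and rings stay untouched while aqueous work-up frees the phenols.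

Compound list
1 | 3,5-dimethoxyphenol | COc1cc(O)cc(OC)c1 | starting material
2 | 3,5-dimethoxyphenyl N-isopropylcarbamate | COc1cc(OC)cc(OC(=O)NC(C)C)c1 | intermediate
3 | 3,5-dimethoxyphenyl N-(tert-butyldimethylsilyl)-N-isopropylcarbamate (N-TBS carbamate, in situ) | COc1cc(OC)cc(OC(=O)N(C(C)C)[Si](C)(C)C(C)(C)C)c1 | intermediate
4 | aryllithium of 3, lithiated at the ring carbon between the carbamate oxygen and a methoxy group (C2 aryllithium, in situ) | [Li]c1c(OC)cc(OC)cc1OC(=O)N(C(C)C)[Si](C)(C)C(C)(C)C | intermediate
5 | 3,5-dimethoxy-2-(trimethylsilyl)phenyl N-(tert-butyldimethylsilyl)-N-isopropylcarbamate (in situ) | COc1cc(OC)c([Si](C)(C)C)c(OC(=O)N(C(C)C)[Si](C)(C)C(C)(C)C)c1 | intermediate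
6 | 3,5-dimethoxy-2-(trimethylsilyl)phenyl N-isopropylcarbamate | COc1cc(OC)c([Si](C)(C)C)c(OC(=O)NC(C)C)c1 | intermediate
7 | 3,5-dimethoxy-2-(trimethylsilyl)phenol (in situ, as its DBU salt) | COc1cc(O)c([Si](C)(C)C)c(OC)c1 | intermediate
8 | 3,5-dimethoxy-2-(trimethylsilyl)phenyl trifluoromethanesulfonate | COc1cc(OC)c([Si](C)(C)C)c(OS(=O)(=O)C(F)(F)F)c1 | intermediate
9 | methyl undec-10-enoate | C=CCCCCCCCCC(=O)OC | starting material
10 | 2-bromoanisole (1-bromo-2-methoxybenzene) | COc1ccccc1Br | starting material
11 | methyl 11-(9-borabicyclo[3.3.1]nonan-9-yl)undecanoate (in situ) | COC(=O)CCCCCCCCCCB1C2CCCC1CCC2 | intermediate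
12 | methyl 11-(2-methoxyphenyl)undecanoate | COC(=O)CCCCCCCCCCc1ccccc1OC | intermediate
13 | 11-(2-methoxyphenyl)undecanoic acid | COc1ccccc1CCCCCCCCCCC(=O)O | intermediate
14 | 3,5-dimethoxybenzyne (1,2-didehydro-3,5-dimethoxybenzene, in situ) | COC1=CC(OC)=CC#C1 | intermediate
15 | 1-(2-hydroxy-4,6-dimethoxyphenyl)-11-(2-methoxyphenyl)undecan-1-one | COc1ccccc1CCCCCCCCCCC(=O)c1c(O)cc(OC)cc1OC | intermediate
16 | 11-(2-hydroxyphenyl)-1-(2,4,6-trihydroxyphenyl)undecan-1-one (CNP0295227.0) | O=C(CCCCCCCCCCc1ccccc1O)c1c(O)cc(O)cc1O | target

Total step count: 7.
Longest linear sequence: 5 steps (steps 1, 2, 3, 6, 7, from 3,5-dimethoxyphenol). The acid arm (steps 4, 5) joins at step 6.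

Steps most likely to fail

**Step 6.** Three things may go wrong:
- The aryl anion may pick up a proton before the acyl group migrates.
- The product phenoxide may be arylated by a second aryne.
- The aryne may be lost to unproductive pathways at 125 °C.

The fallback replaces the aryne with classical electrophilic acylation. It sets out from 13 and returns at 15. Acid 13 is treated with (COCl)2 and catalytic DMF in CH2Cl2 to give 11-(2-methoxyphenyl)undecanoyl chloride F1. Friedel–Crafts acylation of commercial 1,3,5-trimethoxybenzene follows (AlCl3, CH2Cl2, 0 °C). Its three ring C–H positions are equivalent, so no regiochemical question arises, and it is far more nucleophilic than ring B. This should give 11-(2-methoxyphenyl)-1-(2,4,6-trimethoxyphenyl)undecan-1-one F2. BCl3 (1.1 equiv, CH2Cl2, −78 to 0 °C) then removes one methyl group ortho to the carbonyl by chelation control and delivers 15.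

**Step 7.** The ether cleavage may stall at the methoxy group para to the boron-bound ketone. Prolonged Lewis-acid exposure may also strip the acyl chain from the very electron-rich ring A.

In the fallback ring A enters unprotected, so no ring A ether has to be cleaved. It sets out from 13 and returns at 16. The single unhindered anisole of 13 is cleaved with BBr3 (CH2Cl2, −78 °C to rt) to give 11-(2-hydroxyphenyl)undecanoic acid F3. This acid is heated with commercial phloroglucinol in BF3·OEt2 (80–90 °C). The reaction is a Friedel–Crafts C-acylation of a symmetrical triphenol, a reaction type that tolerates a free phenol in the acid partner, and it should give 16 directly. Because it gives up the aryne step, this is a last resort.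

**Step 2.** Three things may go wrong:
- Lithiation may stray to the position between the two methoxy groups.
- The carbamoyl group may migrate (anionic ortho-Fries) before the silyl quench.
- The electron-rich arylsilane may protodesilylate in the acidic work-up.

In the fallback a halogen fixes the position and silicon is delivered intramolecularly. It sets out from 1 and returns at 8, replacing steps 1–3. NBS (CH2Cl2, −78 to 0 °C) should brominate 1 at the less hindered, twofold-degenerate position ortho to OH and para to OMe, giving 2-bromo-3,5-dimethoxyphenol F4, with any isomer removed by chromatography. HMDS (THF, reflux) gives (2-bromo-3,5-dimethoxyphenoxy)trimethylsilane F5. Treatment with n-BuLi (THF, −78 °C) effects bromine–lithium exchange followed by O-to-C silyl migration (retro-Brook rearrangement) to lithium 3,5-dimethoxy-2-(trimethylsilyl)phenoxide F6. Tf2O traps F6 in the same flask as 8.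

Further compounds
F1 | step 6 | 11-(2-methoxyphenyl)undecanoyl chloride | COc1ccccc1CCCCCCCCCCC(=O)Cl
F2 | step 6 | 11-(2-methoxyphenyl)-1-(2,4,6-trimethoxyphenyl)undecan-1-one | COc1ccccc1CCCCCCCCCCC(=O)c1c(OC)cc(OC)cc1OC
F3 | step 7 | 11-(2-hydroxyphenyl)undecanoic acid | OC(=O)CCCCCCCCCCc1ccccc1O
F4 | step 2 | 2-bromo-3,5-dimethoxyphenol | COc1cc(O)c(Br)c(OC)c1
F5 | step 2 | (2-bromo-3,5-dimethoxyphenoxy)trimethylsilane | COc1cc(O[Si](C)(C)C)c(Br)c(OC)c1
F6 | step 2 | lithium 3,5-dimethoxy-2-(trimethylsilyl)phenoxide | [Li+].[O-]c1cc(OC)cc(OC)c1[Si](C)(C)C
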